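The 20-membered macrocycle is cut at the ether bond between the oxygen on ring C and C3 of ring D. Ring A is the catechol-type ring with its aryloxy O para to the bridge, B is the meta-bridged ring, C is the para-bridged ring, and D has its OH at C4, para to the bridge. Ring D holds this aryloxy oxygen right beside its own C4 hydroxyl, the fingerprint of an oxidative phenol–phenol C–O coupling. Thallium(III) oxidation, then zinc in the same flask, forms O–C3(D) and closes the ring in one operation. The precursor is the open bis(bibenzyl) with a 3,5-dibromophenol (D), a 3,5-dichlorophenol (C) and ring A as methyl ether. All halogens arrive with purchased aldehydes.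

Key step: step 11

Remark: the target has no stereocentre and its SMILES carries no stereodescriptor. The macrocycle is taken as conformationally mobile, so there is no enantiomer to select and the route needs no stereocontrol.

Step 1
Reactants: 1 4-fluoro-3-methoxybenzaldehyde; 2 3-hydroxybenzyl alcohol
Product: 3 4-[3-(hydroxymethyl)phenoxy]-3-methoxybenzaldehyde (A–O–B unit, CHO on ring A, CH2OH on ring B)
Conditions: K2CO3, DMF, 120 °C
Reagents that add atoms: none
Why: Nucleophilic aromatic substitution (SNAr), in which the fluoride is activated by the para formyl group and carbonate deprotonates only the phenol of 2, so the diaryl ether forms chemoselectively with its two arms already differentiated as CHO and CH2OH.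

Step 2
Reactants: 4 3,5-dibromo-4-hydroxybenzaldehyde
Product: 5 4-(benzyloxy)-3,5-dibromobenzaldehyde
Conditions: BnBr, K2CO3, DMF, 60 °C
Reagents that add atoms: benzyl bromide, BrCc1ccccc1
Why: Williamson ether synthesis on the fully deprotonated, acidic dibromophenol installs a group that withstands base, mild acid and diimide.

Step 3
Reactants: 5 4-(benzyloxy)-3,5-dibromobenzaldehyde
Product: 6 [4-(benzyloxy)-3,5-dibromophenyl]methanol
Conditions: NaBH4, THF–MeOH, 0 °C
Reagents that add atoms: none
Why: Borohydride reduction of an aromatic aldehyde leaves the aryl bromides and the benzyl ether untouched.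

Step 4
Reactants: 6 [4-(benzyloxy)-3,5-dibromophenyl]methanol
Product: 7 [4-(benzyloxy)-3,5-dibromobenzyl]triphenylphosphonium bromide
Conditions: PPh3·HBr, MeCN, reflux
Reagents that add atoms: triphenylphosphine hydrobromide, [Br-].[PH+](c1ccccc1)(c1ccccc1)c1ccccc1
Why: Acid-promoted nucleophilic substitution of a benzylic alcohol by triphenylphosphine, in which the alcohol oxygen is protonated in preference to the far less basic dihaloaryl ether oxygen.

Step 5
Reactants: 3 4-[3-(hydroxymethyl)phenoxy]-3-methoxybenzaldehyde; 7 [4-(benzyloxy)-3,5-dibromobenzyl]triphenylphosphonium bromide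
Product: 8 (3-{4-[2-(4-benzyloxy-3,5-dibromophenyl)ethenyl]-2-methoxyphenoxy}phenyl)methanol (E/Z mixture)
Conditions: K2CO3, 18-crown-6 (cat.), CH2Cl2, reflux
Reagents that add atoms: none
Why: Wittig olefination under solid–liquid carbonate/crown ether conditions is mild enough for the free benzylic alcohol and the aryl bromides, and the alkene geometry is irrelevant because step 9 saturates it.

Step 6
Reactants: 8 stilbene alcohol (E/Z mixture)
Product: 9 (3-{4-[2-(4-benzyloxy-3,5-dibromophenyl)ethenyl]-2-methoxyphenoxy}benzyl)triphenylphosphonium bromide (E/Z mixture)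
Conditions: PPh3·HBr, MeCN, reflux
Reagents that add atoms: triphenylphosphine hydrobromide, [Br-].[PH+](c1ccccc1)(c1ccccc1)c1ccccc1
Why: The same acid-promoted substitution of a benzylic alcohol by triphenylphosphine applies, and at worst it isomerises the stilbene double bond, which does not matter.

Step 7
Reactants: 10 3,5-dichloro-4-hydroxybenzaldehyde
Product: 11 4-(benzyloxy)-3,5-dichlorobenzaldehyde
Conditions: BnBr, K2CO3, DMF, 60 °C
Reagents that add atoms: benzyl bromide, BrCc1ccccc1
Why: Williamson ether synthesis removes the phenoxide character that would otherwise deactivate the aldehyde towards olefination.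

Step 8
Reactants: 9 ring-B benzylphosphonium bromide; 11 4-(benzyloxy)-3,5-dichlorobenzaldehyde
Product: 12 bis-stilbene D=A–O–B=C with OBn on rings C and D (E/Z mixture at both alkenes)
Conditions: K2CO3, 18-crown-6 (cat.), CH2Cl2, reflux
Reagents that add atoms: none
Why: A second Wittig olefination pairs an electron-poor, hence reactive, aldehyde with a benzylic phosphonium salt and completes the carbon skeleton with bromine only on ring D and chlorine only on ring C.

Step 9
Reactants: 12 bis-stilbene
Product: 13 open bis(bibenzyl) dibenzyl ether (both bridges CH2CH2)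
Conditions: TsNHNH2 (excess, in portions), NaOAc, DME–H2O, reflux
Reagents that add atoms: none
Why: Diimide reduction transfers two hydrogens in a concerted syn fashion to each 1,2-disubstituted alkene and leaves intact the C–Br, C–Cl and O-benzyl bonds that hydrogenation over palladium would cleave.

Step 10
Reactants: 13 open bis(bibenzyl) dibenzyl ether
Product: 14 seco bisphenol: 2,6-dibromo-4-[2-(4-{3-[2-(3,5-dichloro-4-hydroxyphenyl)ethyl]phenoxy}-3-methoxyphenyl)ethyl]phenol
Conditions: BCl3, pentamethylbenzene, CH2Cl2, −78 to −20 °C; then MeOH/H2O
Reagents that add atoms: none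
Why: In this Lewis acid debenzylation with a cation scavenger, BCl3 ionises both benzyl ethers at low temperature and pentamethylbenzene traps the benzyl cations by Friedel–Crafts alkylation, while the methyl ether, the diaryl ether and the halogens stay inert.

Step 11
Reactants: 14 seco bisphenol
Product: 16 trihalogenated macrocycle (OMe on ring A; Cl on both ring-C carbons flanking the new ether O; ring-D OH flanked by that ether O and one Br), via aryloxy bromodienone 15 (not isolated)
Conditions: Tl(NO3)3·3H2O, THF–MeOH 4:1, ca. 1 mM, −20 to 0 °C; then Zn dust, AcOH, rt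
Reagents that add atoms: none
Why: Thallium(III) withdraws two electrons from ring D, whose dibromophenol has the lower oxidation potential, and the electrophilic phenoxenium-type species is intercepted at C3(–Br) by the hydroxyl oxygen of the dichlorophenol ring C to give dienone 15; zinc in acetic acid then cleaves the sp3 C–Br bond reductively, so ring D regains aromaticity as the ortho-aryloxyphenol 16. The closest known reaction type is the thallium(III) nitrate macrocyclisation of o,o'-dihalogenated bisphenols to isodityrosine-type diaryl ethers in cyclic peptides and diarylheptanoids. The one ring formed is the 20-membered macrocycle, closed end to end by intramolecular O–C bond formation at high dilution between termini already tethered through both CH2CH2 bridges and the A–O–B ether. No stereocentre survives, because the sp3 carbon of 15 arises as a racemate and is erased on rearomatisation. The direction of coupling (oxygen of C onto carbon of D) is secured by bromine versus chlorine, C–C coupling is shut off because every ortho and para position of both phenols is occupied, the two bromines of ring D are equivalent so only one regioisomer can form, and ring A is kept out of the oxidation as its methyl ether. Methanol adducts at the para carbon of ring D are returned to the phenol by the same zinc treatment, so this side path costs conversion and not material.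

Step 12
Reactants: 16 trihalogenated macrocycle
Product: 17 halogen-free macrocycle, ring-A methyl ether
Conditions: H2 (1 atm), 10% Pd/C, NaOAc, MeOH–EtOAc, rt
Reagents that add atoms: none
Why: Catalytic hydrodehalogenation replaces the C–Br and both C–Cl bonds by C–H while acetate buffers the acid released, and the diaryl ethers, the phenol and the methyl ether are unaffected.

Step 13
Reactants: 17 halogen-free macrocycle, ring-A methyl ether
Product: 18 target CNP0329842.0
Conditions: BBr3, CH2Cl2, −78 °C to rt; then H2O
Reagents that add atoms: none
Why: Boron tribromide cleaves the aryl methyl ether (coordination at oxygen, then SN2 attack of bromide on methyl) without breaking the diaryl ethers, and hydrolysis frees the ring-A phenol.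

Compound list
1 | 4-fluoro-3-methoxybenzaldehyde | COc1cc(C=O)ccc1F | starting material
2 | 3-hydroxybenzyl alcohol | OCc1cccc(O)c1 | starting material
3 | 4-[3-(hydroxymethyl)phenoxy]-3-methoxybenzaldehyde | COc1cc(C=O)ccc1Oc1cccc(CO)c1 | intermediate
4 | 3,5-dibromo-4-hydroxybenzaldehyde | O=Cc1cc(Br)c(O)c(Br)c1 | starting material
5 | 4-(benzyloxy)-3,5-dibromobenzaldehyde | O=Cc1cc(Br)c(OCc2ccccc2)c(Br)c1 | intermediate
6 | [4-(benzyloxy)-3,5-dibromophenyl]methanol | OCc1cc(Br)c(OCc2ccccc2)c(Br)c1 | intermediate
7 | [4-(benzyloxy)-3,5-dibromobenzyl]triphenylphosphonium bromide | [Br-].Brc1cc(C[P+](c2ccccc2)(c2ccccc2)c2ccccc2)cc(Br)c1OCc1ccccc1 | intermediate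
8 | stilbene alcohol D=A–O–B–CH2OH, E/Z mixture (no descriptor written) | COc1cc(C=Cc2cc(Br)c(OCc3ccccc3)c(Br)c2)ccc1Oc1cccc(CO)c1 | intermediate
9 | ring-B benzyltriphenylphosphonium bromide of 8, E/Z mixture | [Br-].COc1cc(C=Cc2cc(Br)c(OCc3ccccc3)c(Br)c2)ccc1Oc1cccc(C[P+](c2ccccc2)(c2ccccc2)c2ccccc2)c1 | intermediate
10 | 3,5-dichloro-4-hydroxybenzaldehyde | O=Cc1cc(Cl)c(O)c(Cl)c1 | starting material
11 | 4-(benzyloxy)-3,5-dichlorobenzaldehyde | O=Cc1cc(Cl)c(OCc2ccccc2)c(Cl)c1 | intermediate
12 | bis-stilbene dibenzyl ether, E/Z mixture at both alkenes | COc1cc(C=Cc2cc(Br)c(OCc3ccccc3)c(Br)c2)ccc1Oc1cccc(C=Cc2cc(Cl)c(OCc3ccccc3)c(Cl)c2)c1 | intermediate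
13 | open bis(bibenzyl) dibenzyl ether | COc1cc(CCc2cc(Br)c(OCc3ccccc3)c(Br)c2)ccc1Oc1cccc(CCc2cc(Cl)c(OCc3ccccc3)c(Cl)c2)c1 | intermediate
14 | seco bisphenol (ring D 3,5-dibromo-4-hydroxy, ring C 3,5-dichloro-4-hydroxy, ring A OMe) | COc1cc(CCc2cc(Br)c(O)c(Br)c2)ccc1Oc1cccc(CCc2cc(Cl)c(O)c(Cl)c2)c1 | intermediate
15 | macrocyclic 6-aryloxy-2,6-dibromocyclohexa-2,4-dienone (ring D dearomatised; racemic at the sp3 carbon, transient) | COc1cc2ccc1Oc1cccc(c1)CCc1cc(Cl)c(c(Cl)c1)OC1(Br)C=C(C=C(Br)C1=O)CC2 | intermediate
16 | trihalogenated macrocycle, ring-A methyl ether | COc1cc2ccc1Oc1cccc(c1)CCc1cc(Cl)c(c(Cl)c1)Oc1cc(cc(Br)c1O)CC2 | intermediate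
17 | halogen-free macrocycle, ring-A methyl ether | COc1cc2ccc1Oc1cccc(c1)CCc1ccc(cc1)Oc1cc(ccc1O)CC2 | intermediate
18 | CNP0329842.0, macrocyclic bis(bibenzyl) diphenol (achiral) | Oc1cc2ccc1Oc1cccc(c1)CCc1ccc(cc1)Oc1cc(ccc1O)CC2 | target

Total step count: 13.
Longest linear sequence: 11 steps (4 to 18 through steps 2–6 and 8–13).

Steps most likely to fail

Step 11. Intermolecular coupling may outrun ring closure, solvent may capture the oxidised ring D at its para carbon, or ring A may be over-oxidised. The fallback forms the same O–C3(D) bond by a copper-mediated cross-coupling instead of an oxidation.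
- It sets out from 9. Olefination of 9 with purchased 4-(methoxymethoxy)benzaldehyde under the conditions of step 8 should give the MOM-protected bis-stilbene F1.
- Diimide reduction as in step 9 should give the saturated MOM ether F2.
- HCl in MeOH–THF should free the unhindered ring-C phenol F3.
- An intramolecular Ullmann etherification (CuI, N,N-dimethylglycine, Cs2CO3, dioxane, 100 °C, high dilution) at either of the two equivalent C–Br bonds of ring D should give the bromo benzyl ether macrocycle F4.
- Hydrogenolysis (H2, Pd/C, NaOAc) removes the remaining bromine and the benzyl group together, and the route is rejoined at 17.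

Step 9. The hydrogen transfer may stall after one alkene, because diimide disproportionates faster than it reduces the conjugated E-stilbene units. The fallback sets out from 12 and replaces the stoichiometric reagent by homogeneous catalytic hydrogenation with RhCl(PPh3)3 under a few bar of H2 in toluene–ethanol at 50 °C. A rhodium(I) hydride cycle of this kind adds to disubstituted alkenes but does not insert into aryl–halogen or benzyl–oxygen bonds. It comes back at 13 and makes no new compound (F0).

Step 10. The ring-A methyl ether may be lost through chelation of boron by the two neighbouring oxygens, or benzyl cations may be transferred to the electron-rich ring A. The fallback sets out from 13 and inverts the polarity of the deprotection. Sodium ethanethiolate in DMF at 80 °C attacks the benzylic carbons by SN2 and expels the two well-stabilised 2,6-dihalophenoxides. The methyl group on the much poorer guaiacol-type leaving group should react far more slowly. Acidic work-up returns the route at 14, and no new compound is made (F0).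

Further compounds
F1 | step 11 | MOM-protected bis-stilbene (ring D 3,5-dibromo-4-benzyloxy, ring C 4-methoxymethoxy), E/Z mixture | COc1cc(C=Cc2cc(Br)c(OCc3ccccc3)c(Br)c2)ccc1Oc1cccc(C=Cc2ccc(OCOC)cc2)c1
F2 | step 11 | saturated MOM ether | COc1cc(CCc2cc(Br)c(OCc3ccccc3)c(Br)c2)ccc1Oc1cccc(CCc2ccc(OCOC)cc2)c1
F3 | step 11 | ring-C phenol with ring D as 3,5-dibromo-4-benzyloxyphenyl | COc1cc(CCc2cc(Br)c(OCc3ccccc3)c(Br)c2)ccc1Oc1cccc(CCc2ccc(O)cc2)c1
F4 | step 11 | bromo benzyl ether macrocycle | COc1cc2ccc1Oc1cccc(c1)CCc1ccc(cc1)Oc1cc(cc(Br)c1OCc1ccccc1)CC2
F0 | step 9 | none | none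
F0 | step 10 | none | none
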